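Temperature, held or changed at 10 min, was what set the flasks south-west, east and west apart, since their charges and their running time were alike.

| flask | starting material | reagent | capture agent | free catalyst | temperature | remark | time |
|---|---|---|---|---|---|---|---|
| epsilon | 0.020 M | 3.5 equiv | 2 mM | 5 mol% | 30 °C | run made earlier |  |
| beta | 0.020 M | 5.5 equiv | 2 mM | 5 mol% | 41 °C | run made earlier |  |
| south-west | 0.020 M | 2.50 equiv | 2.00 mM | 5 mol% | 25 °C |  | 15 min |
| east | 0.020 M | 2.50 equiv | 2.00 mM | 5 mol% |  | at 45 °C until 10 min, from then on at 25 °C | 15 min |
| west | 0.020 M | 2.50 equiv | 2.00 mM | 5 mol% | 45 °C |  | 15 min |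

- epsilon (time / min: target / %, starting material / %): 0.667: 1, 93; 1.00: 3, 86; 1.50: 1, 80; 2.50: 5, 70; 4.00: 12, 60; 6.00: 20, 50; 10.0: 31, 33
- beta (time / min: target / %, starting material / %): 0.250: 1, 94; 0.667: 0, 83; 1.00: 3, 78; 2.00: 13, 58; 2.50: 15, 56; 4.00: 28, 41; 5.00: 33, 34

(readings scatter by 2 percentage points)

* the flask with the highest amount of target, in percent of the starting material charged ("all alike" if they lie within 1.5 percentage points) (south-west / east / west / all alike)
* final target, as a percentage of the starting material charged, in south-west
* final target, as a percentage of the starting material charged, in east
* final target, as a percentage of the starting material charged, in west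

- what was read earlier has a scatter of 2 percentage points, one standard deviation
- steps thought possible: starting material + free catalyst -> free catalyst + open intermediate; free catalyst + open intermediate <-> catalyst intermediate; reagent + catalyst intermediate -> free catalyst + target; 2 reagent -> self-condensation product; open intermediate + capture agent -> trapped intermediate

Free catalyst acts on starting material to give open intermediate, and it can then bind that as catalyst intermediate. I expected starting material to follow exp(−kt), with k a pseudo-first-order constant, as long as free catalyst stayed steady. So I read k from the epsilon run in two ways: the reading at 2.50 min gave 0.143 min⁻¹, and the last, at 10.0 min, gave 0.111 min⁻¹. They parted, and the beta run parted likewise, with 0.272 min⁻¹ at 2.00 min against 0.216 min⁻¹ at 5.00 min. The early value was the one that cheated for a long flask, because the constant averaged from the start came out lower later in the run, as binding of free catalyst suggests. I kept the late values, expecting starting material to end above my reckoning.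

The second reading agreed. At the last readings, 36.0 % of the charge in the epsilon run and 33.0 % in the beta run was neither starting material nor target, a gap smaller than twice the scatter, despite different temperature and reagent. Their mean, 34.5 %, is my held-back share, the part of the charge standing as neither starting material nor target.

Target is then one minus exp(−kt) minus that share. Taking ln k as linear in temperature gave 0.0819 min⁻¹ at 25 °C and 0.275 min⁻¹ at 45 °C. My reckoning was 36.2 % in south-west, 61.3 % in east and 63.9 % in west.

The forecast named west, with 27 % in south-west, 61 % in east and 69 % in west, holding that “Hot throughout should still win”. It stood lower than mine in south-west and higher in west.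

The flasks gave 31.7 % in south-west, 56.4 % in east and 60.3 % in west, so west led.

    starting material + free catalyst → free catalyst + open intermediate (k = 1.90 M⁻¹ s⁻¹, Ea = 41.0 kJ mol⁻¹)
    free catalyst + open intermediate ⇌ catalyst intermediate (K = 640 M⁻¹, k = 3.00 M⁻¹ s⁻¹, Ea = 49.0 kJ mol⁻¹, ΔH = −33.0 kJ mol⁻¹)
    reagent + catalyst intermediate → free catalyst + target (k = 1.40 M⁻¹ s⁻¹, Ea = 60.0 kJ mol⁻¹)
    2 reagent → self-condensation product (k = 0.0430 M⁻¹ s⁻¹, Ea = 43.0 kJ mol⁻¹)
    open intermediate + capture agent → trapped intermediate (k = 0.0530 M⁻¹ s⁻¹, Ea = 57.0 kJ mol⁻¹)
    (constants at 25 °C)

In west the share came to 33.6 %, and starting material stood at 6.1 % against 1.62 % from my exponential. In west the binding of open intermediate, by that step alone, had a relaxation half-life of 0.124 min at 15.0 min, far shorter than the 15 min of the run, and at 15.0 min open intermediate was made at 0.899 times the rate it was used, each step taken net.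

A neighbour of west, charged with 0.080 M of starting material, holds 4.00 times the free catalyst, and that factor on k with the same share gives 65.5 % target. The computed neighbour gives 67.3 %.

Readings and results stem from a simulated flask with made-up constants.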